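The runs come from a simulation on assumed constants, and the scatter is random.

I decide to follow a single E molecule to its fork: it meets Z and heads for X, or it meets D and ends as L.

- south: E 0.50 M; Z 2 M; D 0.75 M; run made earlier
- flask: E 0.50 M; Z 2.00 M; D 0.500 M; time 15 d

south run (percent of the E charged): time / h: X / % = 10.0: 9.9; 20.0: 6.5; 25.0: 4.9; 40.0: 1.7

(each reading ± 0.3 percentage points)

- the numbers in the tables scatter by 0.3 percentage points (one standard deviation)
- on the list of suspects stand: E + D -> L; X <-> G; X -> J; E + Z -> X

- time, not beyond 15 d, at which the flask holds most X
- the amount of X, in percent of the E charged, at that time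

The south readings fall from 9.9% at 10.0 h to 1.7% at 40.0 h, so I expect the top of X early. At the start the Z road runs at the same rate in the flask as in south, since E and Z are charged alike, and the D road runs at 0.667 of its south rate. For the flask I carry 4.00, the fork ratio: Z per D, to which the selectivity at the fork, Z road over D road, is proportional. South has 2.67.

In the flask each part of the E charged that goes through D costs the same part of D's charge, while through Z it costs a quarter of that part of Z's charge, so I expect the ratio to climb along the run unless the D road is much the slower. In the flask E and D are charged equally, so the fraction of D left when E reaches zero equals the share of E that went through Z.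

The gain of 1.50 on the first south reading gives 14.9% for the flask, which I hold as high, since the share of E through Z grows more slowly than the ratio itself.

The forecast says 12.5% at 0.42 d: “lower D raises the peak slightly, and it comes early”.

The flask tops at 11.6% at 0.381 d, close to the forecast and below my mark. At the start of the flask E went 2.3 times as fast through D as through Z. By the top the flask's fork ratio has climbed to 6.19, and at 15.0 d, with E at 0%, the flask holds 39.3% of its D, the share of E that took the Z road.

    E + D → L (k = 0.00280 M⁻¹ min⁻¹)
    X ⇌ G (K = 24.0, k = 0.00190 min⁻¹)
    X → J (k = 1.80 × 10⁻⁴ min⁻¹)
    E + Z → X (k = 3.10 × 10⁻⁴ M⁻¹ min⁻¹)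

The neighbour with 0.80 M of Z has a fork ratio of 1.60, which scales the flask's top to 4.65%. Computed, it tops at 5.21% and keeps 23.6% of its D.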